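**Plan** (locants of the hexahydro-1-benzofuran-2-one core: O1, C2 carbonyl, C3 with its exocyclic CH2, ring fusion C3a/C7a, C4 acyloxy, C6 quaternary, C7 alkenyl)
1. Cuts: the C4–O ester of the (Z)-2-(hydroxymethyl)but-2-enoyl unit; then, in one stroke, the lactone bond C2–C3 and the ring-fusion bond C3a–C7a (with O1–C2), giving an open-chain allenyl aldehyde and CO; then C6–C7 by a Claisen disconnection to an allylic but-3-enoate; last the ester and the carbinol C–C bond of the allylic alcohol (vinylogous aldol).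
2. Forward: vinylogous aldol, alkyne-to-allene homologation, esterification, Ireland–Claisen chain assembly, oxidation to the aldehyde, cyclocarbonylation that closes the cyclohexane (C3a–C7a) and then the lactone, acylation at O4, desilylation.
3. Stereochemistry: C4 from a catalyst-controlled vinylogous Mukaiyama aldol; C6 and C7 from a chair Ireland–Claisen rearrangement (E-olefin, E(O) boron enolate, chiral diazaborolidine); C3a and C7a from an all-equatorial chair closure in the key step; the Z side chain from a trans-hydrostannation.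
4. Enabling feature: the α-methylene-γ-butyrolactone O1–C2(=O)–C3(=CH2)–C3a–C7a, fused to the cyclohexane across C3a–C7a, is the [2+2+1] sum of an aldehyde C=O (C7a, O1), the inner C=C of a terminal allene (C3a, C3 and the exocyclic CH2) and CO (C2).

Key step: step 13

Assumption: the sense of induction of the (S,S)-bisphosphoramide in step 2 and of the (R,R)-bromodiazaborolidine in step 10 is taken as the one that gives the configurations drawn; if either proves opposite, its mirror-image form is used and nothing else changes.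

Step 1
Reactants: 1 methyl 3-methylbut-2-enoate
Product: 3 tert-butyl[(1-methoxy-3-methylbuta-1,3-dien-1-yl)oxy]dimethylsilane, via lithium dienolate 2 (not isolated)
Conditions: LiN(i-Pr)2, THF, −78 °C; then t-BuMe2SiCl, DMPU, −78 °C to rt
Reagents that add atoms: tert-butylchlorodimethylsilane, CC(C)(C)[Si](C)(C)Cl
Why: γ-deprotonation of the senecioate and O-silylation of the dienolate (silyl dienol ether formation) should give the vinylogous nucleophile, with no stereocentre formed.

Step 2
Reactants: 3 tert-butyl[(1-methoxy-3-methylbuta-1,3-dien-1-yl)oxy]dimethylsilane; 4 3-(trimethylsilyl)prop-2-ynal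
Product: 5 methyl (2E,5S)-5-hydroxy-3-methyl-7-(trimethylsilyl)hept-2-en-6-ynoate
Conditions: SiCl4, (S,S)-binaphthyldiamine-derived bisphosphoramide (5 mol %), i-Pr2NEt (cat.), CH2Cl2, −78 °C; aq. NaHCO3
Reagents that add atoms: none
Why: Lewis-base-activated SiCl4 vinylogous Mukaiyama aldol reaction, in which the dienolate should attack the conjugated ynal through its γ-carbon on the face selected by the chiral phosphoramide-bound silicon cation, setting C5 as S and forming the E-trisubstituted enoate.

Step 3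
Reactants: 5 methyl (2E,5S)-5-hydroxy-3-methyl-7-(trimethylsilyl)hept-2-en-6-ynoate
Product: 6 methyl (2E,5S)-3-methyl-5-[(triethylsilyl)oxy]-7-(trimethylsilyl)hept-2-en-6-ynoate
Conditions: Et3SiCl, imidazole, DMF, 0 °C
Reagents that add atoms: chlorotriethylsilane, CC[Si](Cl)(CC)CC
Why: Routine silyl ether formation protects the propargylic alcohol with a group that is later removable in the presence of a primary tert-butyldiphenylsilyl ether.

Step 4
Reactants: 6 methyl (2E,5S)-3-methyl-5-[(triethylsilyl)oxy]-7-(trimethylsilyl)hept-2-en-6-ynoate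
Product: 7 (2E,5S)-3-methyl-5-[(triethylsilyl)oxy]-7-(trimethylsilyl)hept-2-en-6-yn-1-ol
Conditions: i-Bu2AlH, CH2Cl2, −78 °C
Reagents that add atoms: none
Why: 1,2-Hydride reduction of the enoate should give the E-allylic alcohol without touching the silylalkyne, and it removes the base-sensitive enoate before the alkyne is unmasked.

Step 5
Reactants: 7 (2E,5S)-3-methyl-5-[(triethylsilyl)oxy]-7-(trimethylsilyl)hept-2-en-6-yn-1-ol
Product: 8 (2E,5S)-3-methyl-5-[(triethylsilyl)oxy]hept-2-en-6-yn-1-ol
Conditions: K2CO3 (cat.), MeOH, 0 °C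
Reagents that add atoms: none
Why: Base-catalysed methanolysis of the C(sp)–Si bond (protodesilylation) is much faster than cleavage of the secondary triethylsilyl ether.

Step 6
Reactants: 8 (2E,5S)-3-methyl-5-[(triethylsilyl)oxy]hept-2-en-6-yn-1-ol
Product: 10 (2E,5S)-3-methyl-5-[(triethylsilyl)oxy]octa-2,6,7-trien-1-ol, via propargylic amine 9 (not isolated)
Conditions: (CH2O)n, CuBr (0.5 equiv), i-Pr2NH, 1,4-dioxane, reflux
Reagents that add atoms: paraformaldehyde (as formaldehyde), C=O
Why: Crabbé homologation (copper-mediated Mannich reaction, then intramolecular hydride transfer from the amine) should turn the terminal alkyne into the terminal allene without touching the carbinol centre.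

Step 7
Reactants: 11 2-methylprop-2-en-1-ol
Product: 13 3-(hydroxymethyl)but-3-enoic acid, via dilithio dianion 12 (not isolated)
Conditions: n-BuLi (2.2 equiv), TMEDA, Et2O–hexane, 0 °C to rt; then CO2, −78 °C; cold dil. HCl to pH 3, immediate extraction
Reagents that add atoms: carbon dioxide, O=C=O
Why: Alkoxide-directed allylic lithiation gives a symmetrical 2-substituted allyl anion, so that carboxylation of the organolithium at either terminus should give the same β,γ-unsaturated hydroxy acid.

Step 8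
Reactants: 13 3-(hydroxymethyl)but-3-enoic acid
Product: 15 3-{[(tert-butyldiphenylsilyl)oxy]methyl}but-3-enoic acid, via bis-silyl compound 14 (not isolated)
Conditions: t-BuPh2SiCl (2.2 equiv), imidazole, DMF, rt; then AcOH–THF–H2O, rt
Reagents that add atoms: tert-butylchlorodiphenylsilane, CC(C)(C)[Si](Cl)(c1ccccc1)c1ccccc1
Why: Exhaustive silylation followed by selective hydrolysis of the labile silyl ester should leave the robust primary silyl ether and the free acid.

Step 9
Reactants: 10 (2E,5S)-3-methyl-5-[(triethylsilyl)oxy]octa-2,6,7-trien-1-ol; 15 3-{[(tert-butyldiphenylsilyl)oxy]methyl}but-3-enoic acid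
Product: 16 (2E,5S)-3-methyl-5-[(triethylsilyl)oxy]octa-2,6,7-trien-1-yl 3-{[(tert-butyldiphenylsilyl)oxy]methyl}but-3-enoate
Conditions: EDC·HCl, DMAP (0.1 equiv), CH2Cl2, 0 °C
Reagents that add atoms: none
Why: Steglich-type carbodiimide esterification of a primary allylic alcohol at low temperature and low DMAP loading should keep the β,γ-unsaturated acid from conjugating.

Step 10
Reactants: 16 (2E,5S)-3-methyl-5-[(triethylsilyl)oxy]octa-2,6,7-trien-1-yl 3-{[(tert-butyldiphenylsilyl)oxy]methyl}but-3-enoate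
Product: 18 (2R,3S)-2-{3-[(tert-butyldiphenylsilyl)oxy]prop-1-en-2-yl}-3-methyl-3-{(2S)-2-[(triethylsilyl)oxy]penta-3,4-dien-1-yl}pent-4-enoic acid, via boron ketene acetal 17 (not isolated)
Conditions: (R,R)-2-bromo-4,5-diphenyl-1,3-bis{[3,5-bis(trifluoromethyl)phenyl]sulfonyl}-1,3,2-diazaborolidine, Et3N, toluene–hexane, −78 °C; then 4 °C; aqueous work-up
Reagents that add atoms: none
Why: Enantioselective Ireland–Claisen rearrangement of a chiral O-boron ketene acetal, in which soft enolisation in a non-polar medium should give the enolate with the alkenyl group trans to O–B, the chair transition state with the E-olefin (chain equatorial, methyl axial) sets the C2/C3 relationship, and the diazaborolidine selects the enolate face, so that C2 becomes R and the quaternary C3 becomes S.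

Step 11
Reactants: 18 (2R,3S)-2-{3-[(tert-butyldiphenylsilyl)oxy]prop-1-en-2-yl}-3-methyl-3-{(2S)-2-[(triethylsilyl)oxy]penta-3,4-dien-1-yl}pent-4-enoic acid
Product: 19 (2R,3S)-2-{3-[(tert-butyldiphenylsilyl)oxy]prop-1-en-2-yl}-3-methyl-3-{(2S)-2-[(triethylsilyl)oxy]penta-3,4-dien-1-yl}pent-4-en-1-ol
Conditions: LiAlH4, Et2O, 0 °C to rt
Reagents that add atoms: none
Why: Hydride reduction of the carboxylic acid should give the primary alcohol while silyl ethers, isolated alkenes and the allene stay intact.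

Step 12
Reactants: 19 (2R,3S)-2-{3-[(tert-butyldiphenylsilyl)oxy]prop-1-en-2-yl}-3-methyl-3-{(2S)-2-[(triethylsilyl)oxy]penta-3,4-dien-1-yl}pent-4-en-1-ol
Product: 20 (2R,3S)-2-{3-[(tert-butyldiphenylsilyl)oxy]prop-1-en-2-yl}-3-methyl-3-{(2S)-2-[(triethylsilyl)oxy]penta-3,4-dien-1-yl}pent-4-enal
Conditions: Dess–Martin periodinane, pyridine, CH2Cl2, 0 °C; used at once
Reagents that add atoms: none
Why: Buffered Dess–Martin oxidation is mild enough to give the α-branched β,γ-unsaturated aldehyde without epimerisation or conjugation.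

Step 13
Reactants: 20 (2R,3S)-2-{3-[(tert-butyldiphenylsilyl)oxy]prop-1-en-2-yl}-3-methyl-3-{(2S)-2-[(triethylsilyl)oxy]penta-3,4-dien-1-yl}pent-4-enal
Product: 21 (3aS,4S,6S,7R,7aR)-7-{3-[(tert-butyldiphenylsilyl)oxy]prop-1-en-2-yl}-6-ethenyl-6-methyl-3-methylidene-4-[(triethylsilyl)oxy]hexahydro-1-benzofuran-2(3H)-one
Conditions: Mo(CO)6 (1.2 equiv), Me2SO (10 equiv), toluene, 90–100 °C
Reagents that add atoms: molybdenum hexacarbonyl Mo(CO)6 (delivers one CO), [Mo].[C-]#[O+].[C-]#[O+].[C-]#[O+].[C-]#[O+].[C-]#[O+].[C-]#[O+]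
Why: Me2SO-assisted loss of CO frees sites on zerovalent molybdenum, which binds the aldehyde C=O and the inner allene C=C of 20; oxidative cyclisation forms C3a–C7a and an oxamolybdacyclopentane carrying the exocyclic methylene, CO inserts into the Mo–C3 bond (C2–C3), and reductive elimination closes O1–C2. The closest known reaction type is the Mo(CO)6- or Ru3(CO)12-mediated hetero-Pauson–Khand cyclocarbonylation of allenyl aldehydes to fused α-methylene-γ-butyrolactones. The cyclohexane closes in a 6-exo sense by C–C coupling of the carbonyl carbon with the proximal allene carbon inside the metal coordination sphere, and the five-membered lactone then closes by carbonylative [2+2+1] assembly (migratory insertion, then C–O reductive elimination). C7a and C3a are set in the oxidative cyclisation: in the chair-like array fixed by the resident centres (4-OSiEt3, the C7 alkenyl group and the C6 vinyl equatorial, C6 methyl axial) the carbonyl oxygen should go equatorial, because an axial oxygen would be 1,3-diaxial to the C6 methyl, and the allene terminus should go equatorial, which gives the trans ring fusion. The step needs site selectivity for the inner allene π bond over the terminal one and over the vinyl and 1,1-disubstituted alkenes, secured by ring size (only this bond gives a six-membered carbocycle) and by the known preference of molybdenum for the proximal allene bond; it also needs the face selectivity just described, which rests on the equatorial placement of the resident substituents.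

Step 14
Reactants: 21 (3aS,4S,6S,7R,7aR)-7-{3-[(tert-butyldiphenylsilyl)oxy]prop-1-en-2-yl}-6-ethenyl-6-methyl-3-methylidene-4-[(triethylsilyl)oxy]hexahydro-1-benzofuran-2(3H)-one
Product: 22 (3aR,4S,6S,7R,7aR)-7-{3-[(tert-butyldiphenylsilyl)oxy]prop-1-en-2-yl}-6-ethenyl-4-hydroxy-6-methyl-3-methylidenehexahydro-1-benzofuran-2(3H)-one
Conditions: HF·pyridine, pyridine, THF, 0 °C
Reagents that add atoms: none
Why: Buffered fluoride desilylation should cleave the secondary triethylsilyl ether much faster than the primary tert-butyldiphenylsilyl ether and leave the α-methylene lactone untouched.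

Step 15
Reactants: 23 but-2-yn-1-ol
Product: 24 (2Z)-2-(tributylstannyl)but-2-en-1-ol
Conditions: n-Bu3SnH, [Cp*RuCl]4 (cat.), CH2Cl2, rt
Reagents that add atoms: tributylstannane, CCCC[SnH](CCCC)CCCC
Why: Ruthenium-catalysed trans-hydrostannation, in which the free hydroxyl directs tin to the proximal carbon and the anti addition of H and Sn places the methyl group cis to tin.

Step 16
Reactants: 24 (2Z)-2-(tributylstannyl)but-2-en-1-ol
Product: 25 tert-butyldimethyl{[(2Z)-2-(tributylstannyl)but-2-en-1-yl]oxy}silane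
Conditions: t-BuMe2SiCl, imidazole, CH2Cl2, rt
Reagents that add atoms: tert-butylchlorodimethylsilane, CC(C)(C)[Si](C)(C)Cl
Why: Routine silyl ether formation masks the hydroxyl for the organolithium step.

Step 17
Reactants: 25 tert-butyldimethyl{[(2Z)-2-(tributylstannyl)but-2-en-1-yl]oxy}silane
Product: 26 tert-butyl{[(2Z)-2-iodobut-2-en-1-yl]oxy}dimethylsilane
Conditions: I2, CH2Cl2, 0 °C
Reagents that add atoms: iodine, II
Why: Iododestannylation of an alkenylstannane proceeds with retention of the double-bond geometry.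

Step 18
Reactants: 26 tert-butyl{[(2Z)-2-iodobut-2-en-1-yl]oxy}dimethylsilane
Product: 28 (2Z)-2-({[tert-butyl(dimethyl)silyl]oxy}methyl)but-2-enoic acid, via vinyllithium 27 (not isolated)
Conditions: t-BuLi (2.1 equiv), Et2O, −78 °C; then CO2; cold dil. HCl to pH 4
Reagents that add atoms: carbon dioxide, O=C=O
Why: Iodine–lithium exchange and carboxylation of the configurationally stable alkenyllithium at −78 °C should both proceed with retention, leaving the methyl group cis to the carboxyl.

Step 19
Reactants: 28 (2Z)-2-({[tert-butyl(dimethyl)silyl]oxy}methyl)but-2-enoic acid; 22 (3aR,4S,6S,7R,7aR)-7-{3-[(tert-butyldiphenylsilyl)oxy]prop-1-en-2-yl}-6-ethenyl-4-hydroxy-6-methyl-3-methylidenehexahydro-1-benzofuran-2(3H)-one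
Product: 30 (3aR,4S,6S,7R,7aR)-7-{3-[(tert-butyldiphenylsilyl)oxy]prop-1-en-2-yl}-6-ethenyl-6-methyl-3-methylidene-2-oxooctahydro-1-benzofuran-4-yl (2Z)-2-({[tert-butyl(dimethyl)silyl]oxy}methyl)but-2-enoate, via mixed anhydride 29 (not isolated)
Conditions: 2,4,6-trichlorobenzoyl chloride, Et3N, toluene, rt; then 22, DMAP, toluene, rt
Reagents that add atoms: none
Why: Yamaguchi esterification through the mixed anhydride should acylate the equatorial secondary alcohol at room temperature, where the Z-enoate is expected to keep its geometry.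

Step 20
Reactants: 30 (3aR,4S,6S,7R,7aR)-7-{3-[(tert-butyldiphenylsilyl)oxy]prop-1-en-2-yl}-6-ethenyl-6-methyl-3-methylidene-2-oxooctahydro-1-benzofuran-4-yl (2Z)-2-({[tert-butyl(dimethyl)silyl]oxy}methyl)but-2-enoate
Product: 31 (3aR,4S,6S,7R,7aR)-6-ethenyl-7-(3-hydroxyprop-1-en-2-yl)-6-methyl-3-methylidene-2-oxooctahydro-1-benzofuran-4-yl (2Z)-2-(hydroxymethyl)but-2-enoate
Conditions: HF·pyridine (excess), THF–pyridine, 0 °C to rt
Reagents that add atoms: none
Why: Global fluoride desilylation under mildly acidic conditions should free both primary alcohols without conjugate addition to the α-methylene lactone or acyl migration.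

**Compound list**
1 | methyl 3-methylbut-2-enoate | COC(=O)C=C(C)C | starting material
2 | lithium 1-methoxy-3-methylbuta-1,3-dien-1-olate | COC(=CC(C)=C)O[Li] | intermediate (not isolated)
3 | tert-butyl[(1-methoxy-3-methylbuta-1,3-dien-1-yl)oxy]dimethylsilane | COC(=CC(C)=C)O[Si](C)(C)C(C)(C)C | intermediate
4 | 3-(trimethylsilyl)prop-2-ynal | C[Si](C)(C)C#CC=O | starting material
5 | methyl (2E,5S)-5-hydroxy-3-methyl-7-(trimethylsilyl)hept-2-en-6-ynoate | COC(=O)/C=C(\C)C[C@H](O)C#C[Si](C)(C)C | intermediate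
6 | methyl (2E,5S)-3-methyl-5-[(triethylsilyl)oxy]-7-(trimethylsilyl)hept-2-en-6-ynoate | COC(=O)/C=C(\C)C[C@H](O[Si](CC)(CC)CC)C#C[Si](C)(C)C | intermediate
7 | (2E,5S)-3-methyl-5-[(triethylsilyl)oxy]-7-(trimethylsilyl)hept-2-en-6-yn-1-ol | OC/C=C(\C)C[C@H](O[Si](CC)(CC)CC)C#C[Si](C)(C)C | intermediate
8 | (2E,5S)-3-methyl-5-[(triethylsilyl)oxy]hept-2-en-6-yn-1-ol | OC/C=C(\C)C[C@H](O[Si](CC)(CC)CC)C#C | intermediate
9 | (2E,5S)-8-(diisopropylamino)-3-methyl-5-[(triethylsilyl)oxy]oct-2-en-6-yn-1-ol | OC/C=C(\C)C[C@H](O[Si](CC)(CC)CC)C#CCN(C(C)C)C(C)C | intermediate (not isolated)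
10 | (2E,5S)-3-methyl-5-[(triethylsilyl)oxy]octa-2,6,7-trien-1-ol | OC/C=C(\C)C[C@H](O[Si](CC)(CC)CC)C=C=C | intermediate
11 | 2-methylprop-2-en-1-ol | CC(=C)CO | starting material
12 | lithium 2-(lithiomethyl)prop-2-en-1-olate | [Li]CC(=C)CO[Li] | intermediate (not isolated)
13 | 3-(hydroxymethyl)but-3-enoic acid | OCC(=C)CC(=O)O | intermediate
14 | tert-butyldiphenylsilyl 3-{[(tert-butyldiphenylsilyl)oxy]methyl}but-3-enoate | C=C(CO[Si](c1ccccc1)(c1ccccc1)C(C)(C)C)CC(=O)O[Si](c1ccccc1)(c1ccccc1)C(C)(C)C | intermediate (not isolated)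
15 | 3-{[(tert-butyldiphenylsilyl)oxy]methyl}but-3-enoic acid | C=C(CO[Si](c1ccccc1)(c1ccccc1)C(C)(C)C)CC(=O)O | intermediate
16 | (2E,5S)-3-methyl-5-[(triethylsilyl)oxy]octa-2,6,7-trien-1-yl 3-{[(tert-butyldiphenylsilyl)oxy]methyl}but-3-enoate | C=C(CO[Si](c1ccccc1)(c1ccccc1)C(C)(C)C)CC(=O)OC/C=C(\C)C[C@H](O[Si](CC)(CC)CC)C=C=C | intermediate
17 | O-boron ketene acetal of 16 with the (R,R)-diazaborolidine (alkenyl group trans to O–B) | C=C(CO[Si](c1ccccc1)(c1ccccc1)C(C)(C)C)/C=C(/OB1N(S(=O)(=O)c2cc(C(F)(F)F)cc(C(F)(F)F)c2)[C@H](c2ccccc2)[C@@H](c2ccccc2)N1S(=O)(=O)c1cc(C(F)(F)F)cc(C(F)(F)F)c1)OC/C=C(\C)C[C@H](O[Si](CC)(CC)CC)C=C=C | intermediate (not isolated)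
18 | (2R,3S)-2-{3-[(tert-butyldiphenylsilyl)oxy]prop-1-en-2-yl}-3-methyl-3-{(2S)-2-[(triethylsilyl)oxy]penta-3,4-dien-1-yl}pent-4-enoic acid | C=C[C@](C)(C[C@H](O[Si](CC)(CC)CC)C=C=C)[C@@H](C(=O)O)C(=C)CO[Si](c1ccccc1)(c1ccccc1)C(C)(C)C | intermediate
19 | (2R,3S)-2-{3-[(tert-butyldiphenylsilyl)oxy]prop-1-en-2-yl}-3-methyl-3-{(2S)-2-[(triethylsilyl)oxy]penta-3,4-dien-1-yl}pent-4-en-1-ol | C=C[C@](C)(C[C@H](O[Si](CC)(CC)CC)C=C=C)[C@@H](CO)C(=C)CO[Si](c1ccccc1)(c1ccccc1)C(C)(C)C | intermediate
20 | (2R,3S)-2-{3-[(tert-butyldiphenylsilyl)oxy]prop-1-en-2-yl}-3-methyl-3-{(2S)-2-[(triethylsilyl)oxy]penta-3,4-dien-1-yl}pent-4-enal | C=C[C@](C)(C[C@H](O[Si](CC)(CC)CC)C=C=C)[C@@H](C=O)C(=C)CO[Si](c1ccccc1)(c1ccccc1)C(C)(C)C | intermediate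
21 | (3aS,4S,6S,7R,7aR)-7-{3-[(tert-butyldiphenylsilyl)oxy]prop-1-en-2-yl}-6-ethenyl-6-methyl-3-methylidene-4-[(triethylsilyl)oxy]hexahydro-1-benzofuran-2(3H)-one (trans-fused lactone) | C=C[C@]1(C)C[C@H](O[Si](CC)(CC)CC)[C@H]2C(=C)C(=O)O[C@@H]2[C@H]1C(=C)CO[Si](c1ccccc1)(c1ccccc1)C(C)(C)C | intermediate
22 | (3aR,4S,6S,7R,7aR)-7-{3-[(tert-butyldiphenylsilyl)oxy]prop-1-en-2-yl}-6-ethenyl-4-hydroxy-6-methyl-3-methylidenehexahydro-1-benzofuran-2(3H)-one | C=C[C@]1(C)C[C@H](O)[C@H]2C(=C)C(=O)O[C@@H]2[C@H]1C(=C)CO[Si](c1ccccc1)(c1ccccc1)C(C)(C)C | intermediate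
23 | but-2-yn-1-ol | CC#CCO | starting material
24 | (2Z)-2-(tributylstannyl)but-2-en-1-ol | C/C=C(/CO)[Sn](CCCC)(CCCC)CCCC | intermediate
25 | tert-butyldimethyl{[(2Z)-2-(tributylstannyl)but-2-en-1-yl]oxy}silane | C/C=C(/CO[Si](C)(C)C(C)(C)C)[Sn](CCCC)(CCCC)CCCC | intermediate
26 | tert-butyl{[(2Z)-2-iodobut-2-en-1-yl]oxy}dimethylsilane | C/C=C(/CO[Si](C)(C)C(C)(C)C)I | intermediate
27 | 1-({[tert-butyl(dimethyl)silyl]oxy}methyl)prop-1-en-1-yllithium (methyl cis to lithium) | C/C=C(/CO[Si](C)(C)C(C)(C)C)[Li] | intermediate (not isolated)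
28 | (2Z)-2-({[tert-butyl(dimethyl)silyl]oxy}methyl)but-2-enoic acid | C/C=C(/CO[Si](C)(C)C(C)(C)C)C(=O)O | intermediate
29 | (2Z)-2-({[tert-butyl(dimethyl)silyl]oxy}methyl)but-2-enoic 2,4,6-trichlorobenzoic anhydride | C/C=C(/CO[Si](C)(C)C(C)(C)C)C(=O)OC(=O)c1c(Cl)cc(Cl)cc1Cl | intermediate (not isolated)
30 | (3aR,4S,6S,7R,7aR)-7-{3-[(tert-butyldiphenylsilyl)oxy]prop-1-en-2-yl}-6-ethenyl-6-methyl-3-methylidene-2-oxooctahydro-1-benzofuran-4-yl (2Z)-2-({[tert-butyl(dimethyl)silyl]oxy}methyl)but-2-enoate | C=C[C@]1(C)C[C@H](OC(=O)/C(=C\C)CO[Si](C)(C)C(C)(C)C)[C@H]2C(=C)C(=O)O[C@@H]2[C@H]1C(=C)CO[Si](c1ccccc1)(c1ccccc1)C(C)(C)C | intermediate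
31 | (3aR,4S,6S,7R,7aR)-6-ethenyl-7-(3-hydroxyprop-1-en-2-yl)-6-methyl-3-methylidene-2-oxooctahydro-1-benzofuran-4-yl (2Z)-2-(hydroxymethyl)but-2-enoate | C=C[C@]1(C)C[C@H](OC(=O)/C(=C\C)CO)[C@H]2C(=C)C(=O)O[C@@H]2[C@H]1C(=C)CO | target

**Step count and risks**
Total steps: 20. Longest linear sequence: 14 steps (steps 1–6, 9–14, 19 and 20).

Step 13 is the most likely to fail. Attack on the other allene face through an axial allene would give a cis ring fusion, which five-membered metallacycles tolerate well. In addition, at 100 °C the 3,4-disubstituted hexa-1,5-diene unit may undergo Cope rearrangement and the aldehyde α-carbon may enolise (epimerisation or conjugation). The fallback sets out from alcohol 19 and comes back at lactone 21, and it separates the two bond formations. Pd(PPh3)4-catalysed addition of hexabutyldistannane (Bu3Sn–SnBu3) across the terminal allene C=C under equilibrating conditions (toluene, 80 °C) should give the 2-stannylallylstannane F1. Parikh–Doering oxidation should give the aldehyde F2. BF3·OEt2 at −78 °C should bring about the intramolecular allylstannane–aldehyde addition through an open transition state, a closure type known to favour the trans 2-alkenyl alcohol in six-membered ring formation, to give the trans-cyclohexanol F3 with a 1-stannylvinyl group. Iododestannylation (I2, CH2Cl2, 0 °C) should give the vinyl iodide F4. Cyclocarbonylation with zerovalent palladium (Pd(PPh3)4, CO 1 atm, Et3N, MeCN, 50 °C) then closes the α-methylene lactone 21.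

Step 10 is the second risk. The β,γ-unsaturated ester may give the other enolate geometry or a mixture, which would erode the C2/C3 relationship. The controller may discriminate poorly between the enolate faces with this trisubstituted olefin. The rearrangement to a quaternary centre is slow, so the Lewis-acidic bromoborane may cleave silyl ethers in the meantime. The fallback sets out from ester 16 and comes back at acid 18 by a classical Ireland–Claisen rearrangement without a chiral reagent. LiN(i-Pr)2 in THF at −78 °C (kinetic E(O) enolate) and Me3SiCl, then warming to rt, should give the trimethylsilyl ketene acetal F5. Its chair rearrangement should give the trimethylsilyl ester F6 and the diastereomeric trimethylsilyl ester F7, which are hydrolysed on work-up to acid 18 and the (2S,3R) diastereomeric acid F8. Because the silyloxy-bearing centre is already in place, the two chair products are diastereomers and not enantiomers, so 18 can be separated by chromatography (if needed after reduction to 19). Absolute control is traded for a separation.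

Step 19 is the third risk. Activation of the acid in the presence of DMAP may isomerise the Z-enoate to the E-isomer through reversible conjugate addition or ketene formation, and acylation of the hindered secondary alcohol may be slow. The fallback sets out from alcohol 22 and vinyl iodide 26 and comes back at ester 30. Alkoxycarbonylation of 26 with 22 as the nucleophile, catalysed by divalent palladium (PdCl2(PPh3)2, CO 1 atm, Et3N, DMF, 60 °C), forms the ester through an acylpalladium species with retention of the alkene geometry and without a free activated acid. This fallback makes no compound outside the list (F0).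

**Further compounds**
F1 | step 13 | (2R,3S)-2-{3-[(tert-butyldiphenylsilyl)oxy]prop-1-en-2-yl}-3-methyl-3-{(2S)-4,5-bis(tributylstannyl)-2-[(triethylsilyl)oxy]pent-3-en-1-yl}pent-4-en-1-ol | C=C[C@](C)(C[C@H](O[Si](CC)(CC)CC)C=C(C[Sn](CCCC)(CCCC)CCCC)[Sn](CCCC)(CCCC)CCCC)[C@@H](CO)C(=C)CO[Si](c1ccccc1)(c1ccccc1)C(C)(C)C
F2 | step 13 | (2R,3S)-2-{3-[(tert-butyldiphenylsilyl)oxy]prop-1-en-2-yl}-3-methyl-3-{(2S)-4,5-bis(tributylstannyl)-2-[(triethylsilyl)oxy]pent-3-en-1-yl}pent-4-enal | C=C[C@](C)(C[C@H](O[Si](CC)(CC)CC)C=C(C[Sn](CCCC)(CCCC)CCCC)[Sn](CCCC)(CCCC)CCCC)[C@@H](C=O)C(=C)CO[Si](c1ccccc1)(c1ccccc1)C(C)(C)C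
F3 | step 13 | trans-cyclohexanol corresponding to 21 with a 1-(tributylstannyl)ethenyl group in place of the lactone carbonyl and a free hydroxyl at the former C7a (ring configuration as in 21) | C=C[C@]1(C)C[C@H](O[Si](CC)(CC)CC)[C@@H](C(=C)[Sn](CCCC)(CCCC)CCCC)[C@H](O)[C@H]1C(=C)CO[Si](c1ccccc1)(c1ccccc1)C(C)(C)C
F4 | step 13 | the corresponding 1-iodoethenyl cyclohexanol (ring configuration as in 21) | C=C[C@]1(C)C[C@H](O[Si](CC)(CC)CC)[C@@H](C(=C)I)[C@H](O)[C@H]1C(=C)CO[Si](c1ccccc1)(c1ccccc1)C(C)(C)C
F5 | step 10 | trimethylsilyl ketene acetal of ester 16 (alkenyl group trans to OSiMe3) | C=C(CO[Si](c1ccccc1)(c1ccccc1)C(C)(C)C)/C=C(/O[Si](C)(C)C)OC/C=C(\C)C[C@H](O[Si](CC)(CC)CC)C=C=C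
F6 | step 10 | trimethylsilyl ester of acid 18 | C=C[C@](C)(C[C@H](O[Si](CC)(CC)CC)C=C=C)[C@@H](C(=O)O[Si](C)(C)C)C(=C)CO[Si](c1ccccc1)(c1ccccc1)C(C)(C)C
F7 | step 10 | trimethylsilyl ester of acid F8 | C=C[C@@](C)(C[C@H](O[Si](CC)(CC)CC)C=C=C)[C@H](C(=O)O[Si](C)(C)C)C(=C)CO[Si](c1ccccc1)(c1ccccc1)C(C)(C)C
F8 | step 10 | (2S,3R)-2-{3-[(tert-butyldiphenylsilyl)oxy]prop-1-en-2-yl}-3-methyl-3-{(2S)-2-[(triethylsilyl)oxy]penta-3,4-dien-1-yl}pent-4-enoic acid | C=C[C@@](C)(C[C@H](O[Si](CC)(CC)CC)C=C=C)[C@H](C(=O)O)C(=C)CO[Si](c1ccccc1)(c1ccccc1)C(C)(C)C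
F0 | step 19 | none | none
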